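Ring C is cut at O1–C2 and C4–C4a. This shows the flavanone to be a constitutional isomer of an aryl cinnamate in which O1 of ring A carries acyl carbon C4. Light moves the acyl group from O1 to C4a, the only free ortho carbon because C8 holds the prenyl group. The O1–H thus released is the only free hydroxyl of ring A and adds to C2 under a chiral bifunctional catalyst. One flask thus turns an achiral ester into ring C with the (2S) centre, and alkene isomers formed under light converge. The precursor is a tris-silylated aryl (E)-cinnamate made by Horner–Wadsworth–Emmons olefination.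

Key step: step 7

Assumption: in step 7 whichever of the two pseudoenantiomeric catalysts delivers the (2S) product is taken.
Abbreviations and numbering: TBS = tert-butyldimethylsilyl; prenyl = 3-methylbut-2-enyl. Flavanone numbering (O1, C2–C4, C4a, C5–C8, C8a, ring B primed) is used throughout, also for the precursors.

Step 1
Reactants: 1 phloroglucinol; 2 prenyl bromide
Product: 3 2-prenylphloroglucinol
Conditions: KOH (1 equiv), H2O, 0 °C to rt, 1 in excess
Reagents that add atoms: none
Why: C-alkylation (SN2) of the ambident phloroglucinolate in water, where hydrogen bonding to the oxygens steers the allylic bromide to carbon and the excess of 1 should hold back a second prenylation.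

Step 2
Reactants: 3 2-prenylphloroglucinol
Product: 4 3,5-bis(TBS-oxy)-2-prenylphenol
Conditions: TBSCl (2 equiv), imidazole, DMF, 0 °C
Reagents that add atoms: tert-butyldimethylsilyl chloride, CC(C)(C)[Si](C)(C)Cl
Why: Silyl ether formation under steric control, in which the unhindered hydroxyl para to the prenyl group reacts first and the two hydroxyls beside the prenyl group are equivalent, so the second silylation should give a single bis-ether with one free OH next to the prenyl group.

Step 3
Reactants: 4 3,5-bis(TBS-oxy)-2-prenylphenol; 5 diethylphosphonoacetic acid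
Product: 6 3,5-bis(TBS-oxy)-2-prenylphenyl 2-(diethoxyphosphoryl)acetate
Conditions: DCC, DMAP (cat.), CH2Cl2, 0 °C to rt
Reagents that add atoms: none
Why: Steglich esterification of the only free phenol, run under neutral conditions that spare the prenyl group and the silyl ethers.

Step 4
Reactants: 7 2-bromo-3-hydroxy-4-methoxybenzaldehyde
Product: 8 2-bromo-3-(TBS-oxy)-4-methoxybenzaldehyde
Conditions: TBSCl, imidazole, DMF, rt
Reagents that add atoms: tert-butyldimethylsilyl chloride, CC(C)(C)[Si](C)(C)Cl
Why: Standard silyl ether protection of the single phenol, which keeps it out of the cross-coupling and the olefination.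

Step 5
Reactants: 8 2-bromo-3-(TBS-oxy)-4-methoxybenzaldehyde; 9 tributyl(3-methylbut-2-enyl)stannane
Product: 10 3-(TBS-oxy)-4-methoxy-2-prenylbenzaldehyde
Conditions: Pd(PPh3)4 (5 mol %), toluene, 110 °C
Reagents that add atoms: none
Why: Stille cross-coupling, in which the ortho formyl group helps oxidative addition and C–C bond formation at the unsubstituted allyl terminus should keep the linear prenyl group.

Step 6
Reactants: 6 3,5-bis(TBS-oxy)-2-prenylphenyl 2-(diethoxyphosphoryl)acetate; 10 3-(TBS-oxy)-4-methoxy-2-prenylbenzaldehyde
Product: 11 3,5-bis(TBS-oxy)-2-prenylphenyl (E)-3-[3-(TBS-oxy)-4-methoxy-2-prenylphenyl]acrylate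
Conditions: NaH, THF, 0 °C; then 10, 0 °C to rt
Reagents that add atoms: none
Why: Horner–Wadsworth–Emmons olefination of an aromatic aldehyde with a stabilised phosphonate, which should give the (E)-cinnamate and joins both halves with the aryl ester already in place.

Step 7
Reactants: 11 3,5-bis(TBS-oxy)-2-prenylphenyl (E)-3-[3-(TBS-oxy)-4-methoxy-2-prenylphenyl]acrylate
Product: 13 (2S)-5,7-bis(TBS-oxy)-2-[3-(TBS-oxy)-4-methoxy-2-prenylphenyl]-8-prenylchroman-4-one, via 2'-hydroxychalcone 12 (not isolated)
Conditions: hν (300 nm), degassed toluene (dilute), rt; then dark, quinidine- or quinine-derived 3,5-bis(trifluoromethyl)phenyl thiourea (10 mol %; pseudoenantiomer chosen for the (2S) product), 0 °C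
Reagents that add atoms: none
Why: Excitation of 11 breaks the O1–C4 ester bond homolytically, and the caged aryloxyl/cinnamoyl radical pair recombines at C4a and tautomerises to chalcone 12, which forms C4–C4a and frees O1–H (photo-Fries rearrangement, known for aryl cinnamates). With the lamp off, the bifunctional catalyst closes ring C by intramolecular oxa-Michael addition of O1 to C2 in the 6-endo-trig mode; the closest known reaction types are the tandem photo-Fries/oxa-Michael synthesis of chroman-4-ones and the cinchona-catalysed enantioselective cyclisation of 2'-hydroxychalcones and other o-hydroxyaryl enones. C2 is the only new stereocentre and is controlled by the catalyst: the thiourea binds the C4 carbonyl, the quinuclidine takes the O1 proton, and the phenoxide should reach the Si face of C2, which gives (2S). Site selectivity of the acyl shift rests on the substrate, since C8 is blocked by the prenyl group and the para carbon C6 lies between two bulky silyloxy groups and further from the radical cage. Only O1 can close the ring because O5 and O7 are silylated, so the 8-prenyl and not the 6-prenyl flavanone should form. Alkene isomers made by the light converge because (Z)-12 can return to (E)-12 by reversible conjugate addition of the amine, and 12 should not cyclise in toluene before the catalyst is added, so no racemic background is expected.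

Step 8
Reactants: 13 (2S)-5,7-bis(TBS-oxy)-2-[3-(TBS-oxy)-4-methoxy-2-prenylphenyl]-8-prenylchroman-4-one
Product: 14 (2S)-5,7-dihydroxy-2-(3-hydroxy-4-methoxy-2-prenylphenyl)-8-prenylchroman-4-one (target)
Conditions: TBAF, AcOH (1:1, slight excess per silyl group), THF, 0 °C
Reagents that add atoms: none
Why: Fluoride-driven cleavage of the three aryl silyl ethers, in which acetic acid protonates each phenoxide at once, so base-induced retro-oxa-Michael opening of ring C and loss of the C2 configuration should not occur and the prenyl groups meet no strong acid.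

Compound list
1 | phloroglucinol | Oc1cc(O)cc(O)c1 | starting material
2 | prenyl bromide (1-bromo-3-methylbut-2-ene) | CC(C)=CCBr | starting material
3 | 2-prenylphloroglucinol | CC(C)=CCc1c(O)cc(O)cc1O | intermediate
4 | 3,5-bis(TBS-oxy)-2-prenylphenol | CC(C)=CCc1c(O)cc(O[Si](C)(C)C(C)(C)C)cc1O[Si](C)(C)C(C)(C)C | intermediate
5 | diethylphosphonoacetic acid | CCOP(=O)(CC(=O)O)OCC | starting material
6 | 3,5-bis(TBS-oxy)-2-prenylphenyl 2-(diethoxyphosphoryl)acetate | CCOP(=O)(CC(=O)Oc1cc(O[Si](C)(C)C(C)(C)C)cc(O[Si](C)(C)C(C)(C)C)c1CC=C(C)C)OCC | intermediate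
7 | 2-bromo-3-hydroxy-4-methoxybenzaldehyde | COc1ccc(C=O)c(Br)c1O | starting material
8 | 2-bromo-3-(TBS-oxy)-4-methoxybenzaldehyde | COc1ccc(C=O)c(Br)c1O[Si](C)(C)C(C)(C)C | intermediate
9 | tributyl(3-methylbut-2-enyl)stannane | CCCC[Sn](CCCC)(CCCC)CC=C(C)C | starting material
10 | 3-(TBS-oxy)-4-methoxy-2-prenylbenzaldehyde | COc1ccc(C=O)c(CC=C(C)C)c1O[Si](C)(C)C(C)(C)C | intermediate
11 | 3,5-bis(TBS-oxy)-2-prenylphenyl (E)-3-[3-(TBS-oxy)-4-methoxy-2-prenylphenyl]acrylate | COc1ccc(/C=C/C(=O)Oc2cc(O[Si](C)(C)C(C)(C)C)cc(O[Si](C)(C)C(C)(C)C)c2CC=C(C)C)c(CC=C(C)C)c1O[Si](C)(C)C(C)(C)C | intermediate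
12 | (E)-1-[4,6-bis(TBS-oxy)-2-hydroxy-3-prenylphenyl]-3-[3-(TBS-oxy)-4-methoxy-2-prenylphenyl]prop-2-en-1-one | COc1ccc(/C=C/C(=O)c2c(O)c(CC=C(C)C)c(O[Si](C)(C)C(C)(C)C)cc2O[Si](C)(C)C(C)(C)C)c(CC=C(C)C)c1O[Si](C)(C)C(C)(C)C | intermediate
13 | (2S)-5,7-bis(TBS-oxy)-2-[3-(TBS-oxy)-4-methoxy-2-prenylphenyl]-8-prenylchroman-4-one | COc1ccc([C@@H]2CC(=O)c3c(O[Si](C)(C)C(C)(C)C)cc(O[Si](C)(C)C(C)(C)C)c(CC=C(C)C)c3O2)c(CC=C(C)C)c1O[Si](C)(C)C(C)(C)C | intermediate
14 | (2S)-5,7-dihydroxy-2-(3-hydroxy-4-methoxy-2-prenylphenyl)-8-prenylchroman-4-one | COc1ccc([C@@H]2CC(=O)c3c(O)cc(O)c(CC=C(C)C)c3O2)c(CC=C(C)C)c1O | target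

Total step count: 8
Longest linear sequence: 6 steps (1, 2, 3, 6, 7, 8)

Steps most likely to fail

Step 7. The ring closure may show poor facial selectivity on this crowded, unactivated enone, or the enantiomeric purity may erode through retro-Michael opening. The acyl shift may also be slowed by energy loss through alkene isomerisation. The fallback sets out from 11 and replaces catalyst control by a resolution. The irradiation is run alone and chalcone 12 is isolated. An achiral amine base (DABCO, toluene) closes it to the racemic tris-TBS flavanone F1. Asymmetric transfer hydrogenation follows with [Cp*RhCl((R,R)-TsDPEN)] and HCO2H/Et3N, stopped near half conversion. It should reduce the (2R)-enantiomer to the cis-(2R,4R)-flavan-4-ol F2 and leave the (2S)-ketone untouched (kinetic resolution by transfer hydrogenation, known for flavanones). The route is rejoined at 13.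

Step 2. Silylation may run on to the tris-ether or stop early, and the mixture may be hard to separate. The fallback sets out from 1 and places the free hydroxyl next to the prenyl group by mechanism instead of by rate. Silylation of the C3-symmetric triol with two equivalents of TBSCl gives 3,5-bis(TBS-oxy)phenol F3. Pd(0)-catalysed O-alkylation with tert-butyl 2-methylbut-3-en-2-yl carbonate gives the 1,1-dimethylallyl aryl ether F4. Aromatic Claisen rearrangement (toluene, 110 °C) then delivers the prenyl group to one of the two equivalent ortho carbons and releases the neighbouring phenol. The route is rejoined at 4, and steps 1 and 2 are both replaced.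

Step 5. Transmetalation may be sluggish at the doubly ortho-substituted bromide, and allylic transposition on palladium may scramble the prenyl group into its branched isomer. The fallback sets out from 8 and builds the side chain in two stages. Stille coupling with allyltributylstannane, which has no regiochemical ambiguity, gives the 2-allyl aldehyde F5. Cross-metathesis with 2-methylbut-2-ene (second-generation Grubbs catalyst, CH2Cl2, 40 °C) then converts the allyl into the prenyl group. The route is rejoined at 10.

Further compounds
F1 | step 7 | racemic 5,7-bis(TBS-oxy)-2-[3-(TBS-oxy)-4-methoxy-2-prenylphenyl]-8-prenylchroman-4-one | COc1ccc(C2CC(=O)c3c(O[Si](C)(C)C(C)(C)C)cc(O[Si](C)(C)C(C)(C)C)c(CC=C(C)C)c3O2)c(CC=C(C)C)c1O[Si](C)(C)C(C)(C)C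
F2 | step 7 | cis-(2R,4R)-5,7-bis(TBS-oxy)-2-[3-(TBS-oxy)-4-methoxy-2-prenylphenyl]-8-prenylchroman-4-ol | COc1ccc([C@H]2C[C@@H](O)c3c(O[Si](C)(C)C(C)(C)C)cc(O[Si](C)(C)C(C)(C)C)c(CC=C(C)C)c3O2)c(CC=C(C)C)c1O[Si](C)(C)C(C)(C)C
F3 | step 2 | 3,5-bis(TBS-oxy)phenol | Oc1cc(O[Si](C)(C)C(C)(C)C)cc(O[Si](C)(C)C(C)(C)C)c1
F4 | step 2 | 1,3-bis(TBS-oxy)-5-(2-methylbut-3-en-2-yloxy)benzene | C=CC(C)(C)Oc1cc(O[Si](C)(C)C(C)(C)C)cc(O[Si](C)(C)C(C)(C)C)c1
F5 | step 5 | 2-allyl-3-(TBS-oxy)-4-methoxybenzaldehyde | COc1ccc(C=O)c(CC=C)c1O[Si](C)(C)C(C)(C)C
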